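A direct plan would take C8, the carbon that bears the ether oxygen, from the chiral pool: the (S)-lactic acid Weinreb amide A1 would be O-arylated with 2-iodo-1,3-dimethoxybenzene A2 under copper catalysis to give ether A3.
The propenol arm would then be added to the aryl ring, an aryl Grignard reagent would give the α-aryloxy ketone A4, and a chelation-controlled hydride reduction would set the carbinol carbon C7.
The aryl C–O coupling would be the weakest step: a secondary alkoxide would have to displace an iodide flanked by two methoxy groups, and the basic conditions could erode C8.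
The reduction of A4 would be the second: the C8–H beside the carbonyl group would be acidic, and the erythro outcome would rest on a weak chelate through an aryl ether oxygen.
The making of simple dimethoxyarenes and of the vinyl partner from phenols and a stannane would add length without adding complexity.

The route rests on the C7–C8 bond, read as an aldol bond once the methyl carbon C9 is written as a carbonyl carbon. The oxygen of the 2,6-dimethoxyphenoxy ring (ring B) is alkylated while C8 is still an unhindered CH2 of a glycolic acid unit, so the crowded aryl ether needs no aryl C–O coupling. A magnesium-chloride-catalysed anti-aldol addition of the chiral N-(aryloxyacetyl)oxazolidinone to 3,4-dimethoxybenzaldehyde then forms C7–C8 and sets C7 and C8 together in the erythro sense. No α-aryloxy ketone is made or reduced; the acyl carbon is taken down to the C9 methyl group, and the propenol arm is coupled last at the para carbon C1' of ring B.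

Key step: step 3

Assumption: 4-bromo-2,6-dimethoxyphenol, (S)-4-benzyloxazolidin-2-one and (E)-3-(4,4,5,5-tetramethyl-1,3,2-dioxaborolan-2-yl)prop-2-en-1-ol are taken as purchased materials, and the sense of induction in the aldol step is assigned by analogy with N-propionyl imides.

Step 1
Reactants: 1 4-bromo-2,6-dimethoxyphenol
Product: 2 2-(4-bromo-2,6-dimethoxyphenoxy)acetic acid
Conditions: BrCH2CO2H (1.5 equiv), NaOH (3.5 equiv), H2O, 100 °C, 6 h; then 2 M aq HCl to pH 1, 0 °C
Reagents that add atoms: bromoacetic acid, OC(=O)CBr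
Why: Williamson ether synthesis, in which the phenoxide of 1 displaces bromide from the unhindered primary carbon of bromoacetate by SN2, so the oxygen of ring B is joined to the future C8 without any aryl C–O coupling; no stereocentre is formed.

Step 2
Reactants: 2 2-(4-bromo-2,6-dimethoxyphenoxy)acetic acid; 3 (S)-4-benzyloxazolidin-2-one
Product: 5 (S)-4-benzyl-3-[2-(4-bromo-2,6-dimethoxyphenoxy)acetyl]oxazolidin-2-one, via mixed pivalic anhydride 4 (not isolated)
Conditions: t-BuCOCl (1.1 equiv), Et3N (2.5 equiv), THF, −20 °C, 1 h; then 3 (1.0 equiv), LiCl (1.1 equiv), −20 to 23 °C, 12 h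
Reagents that add atoms: none
Why: N-acylation of the oxazolidinone by the mixed-anhydride method, in which pivaloyl chloride activates 2 as anhydride 4 and the LiCl/Et3N-activated oxazolidinone attacks its less hindered aryloxyacetyl carbonyl group; the auxiliary stereocentre is not touched.

Step 3
Reactants: 5 (S)-4-benzyl-3-[2-(4-bromo-2,6-dimethoxyphenoxy)acetyl]oxazolidin-2-one; 6 3,4-dimethoxybenzaldehyde (1.2 equiv)
Product: 9 (S)-4-benzyl-3-[(2R,3R)-2-(4-bromo-2,6-dimethoxyphenoxy)-3-(3,4-dimethoxyphenyl)-3-hydroxypropanoyl]oxazolidin-2-one, via chloromagnesium (Z)-enolate 7 (not isolated), via O-trimethylsilyl aldol adduct 8 (not isolated)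
Conditions: MgCl2 (20 mol %), Et3N (2.0 equiv), Me3SiCl (1.5 equiv), EtOAc, 23 °C, 24 h; then THF/1 M aq HCl (5:1), 23 °C, 30 min
Reagents that add atoms: none
Why: Magnesium-halide-catalysed direct anti-aldol reaction of an N-acyloxazolidinone by soft enolisation, the closest known reaction type being the same reaction of N-propionyloxazolidinones with aromatic aldehydes: MgCl2 and Et3N convert 5 into the chelated (Z)-enolate 7, which adds to the non-enolisable aldehyde 6, and Me3SiCl silylates the magnesium aldolate to 8, which frees the metal for turnover and blocks retro-aldol equilibration. No ring is closed. C8 is set by the benzyl group of the auxiliary, which shields one face of the chelated enolate so that the aldehyde should add to the other, and C7 is set relative to C8 by the boat-like transition state of this magnesium enolate, in which the aldehyde aryl group turns away from the oxazolidinone and the C7 oxygen and the C8 aryloxy group end up anti (erythro). The step needs anti over syn selectivity and a single enolate face; the fixed (Z)-geometry of the chelated imide enolate should secure the first and the auxiliary the second, while the α-aryloxy group only makes the soft enolisation easier. The acid treatment that removes the silyl group is kept short and dilute so that the electron-rich benzylic alcohol is not ionised.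

Step 4
Reactants: 9 (S)-4-benzyl-3-[(2R,3R)-2-(4-bromo-2,6-dimethoxyphenoxy)-3-(3,4-dimethoxyphenyl)-3-hydroxypropanoyl]oxazolidin-2-one
Product: 10 (1R,2S)-2-(4-bromo-2,6-dimethoxyphenoxy)-1-(3,4-dimethoxyphenyl)propane-1,3-diol
Conditions: LiBH4 (2.0 equiv), MeOH (2.0 equiv), THF, 0 °C, 2 h; sat. aq NH4Cl
Reagents that add atoms: none
Why: Reductive cleavage of the N-acyloxazolidinone by LiBH4 (hydride acyl substitution, then reduction of the aldehyde) turns the acyl carbon into the C9 hydroxymethyl group and returns the auxiliary, while C7 and C8 are not involved and C8 is no longer α to a carbonyl group afterwards.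

Step 5
Reactants: 10 (1R,2S)-2-(4-bromo-2,6-dimethoxyphenoxy)-1-(3,4-dimethoxyphenyl)propane-1,3-diol
Product: 11 (2S,3R)-2-(4-bromo-2,6-dimethoxyphenoxy)-3-(3,4-dimethoxyphenyl)-3-hydroxypropyl 4-methylbenzenesulfonate
Conditions: TsCl (1.1 equiv), Et3N (1.5 equiv), DMAP (5 mol %), CH2Cl2, 0 °C, 6 h
Reagents that add atoms: 4-methylbenzenesulfonyl chloride, Cc1ccc(cc1)S(=O)(=O)Cl
Why: Chemoselective O-sulfonylation of the primary C9 hydroxyl, which is far less hindered than the secondary benzylic C7 hydroxyl beside the aryloxy-bearing C8; no stereocentre is affected.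

Step 6
Reactants: 11 (2S,3R)-2-(4-bromo-2,6-dimethoxyphenoxy)-3-(3,4-dimethoxyphenyl)-3-hydroxypropyl 4-methylbenzenesulfonate
Product: 12 (1R,2S)-2-(4-bromo-2,6-dimethoxyphenoxy)-1-(3,4-dimethoxyphenyl)propan-1-ol
Conditions: LiBHEt3 (3.0 equiv), THF, 0 °C, 2 h; then H2O, 0 °C
Reagents that add atoms: none
Why: Hydride SN2 displacement of a primary tosylate (LiBHEt3 reduction) converts C9 into the methyl group; the C7 alkoxide is held as its triethylborane complex, which should disfavour oxetane closure and fragmentation, the aryl bromide is inert at this temperature, and C7 and C8 keep their configuration.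

Step 7
Reactants: 12 (1R,2S)-2-(4-bromo-2,6-dimethoxyphenoxy)-1-(3,4-dimethoxyphenyl)propan-1-ol; 13 (E)-3-(4,4,5,5-tetramethyl-1,3,2-dioxaborolan-2-yl)prop-2-en-1-ol (1.3 equiv)
Product: 14 (1R,2S)-1-(3,4-dimethoxyphenyl)-2-{4-[(E)-3-hydroxyprop-1-en-1-yl]-2,6-dimethoxyphenoxy}propan-1-ol (CNP0155793.1)
Conditions: Pd(dppf)Cl2 (5 mol %), K3PO4 (3.0 equiv), 1,4-dioxane/H2O (5:1), 80 °C, 6 h, Ar
Reagents that add atoms: none
Why: Suzuki–Miyaura coupling, in which zerovalent palladium inserts into the C1'–Br bond of ring B, the phosphate-activated (E)-alkenylboronate transmetalates with retention and reductive elimination gives the (E)-propenol arm; free hydroxyl groups are tolerated and no stereocentre is touched.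

**Compound list**
1 | 4-bromo-2,6-dimethoxyphenol | COc1cc(Br)cc(OC)c1O | starting material
2 | 2-(4-bromo-2,6-dimethoxyphenoxy)acetic acid | OC(=O)COc1c(OC)cc(Br)cc1OC | intermediate
3 | (S)-4-benzyloxazolidin-2-one | O=C1OC[C@H](Cc2ccccc2)N1 | starting material
4 | 2-(4-bromo-2,6-dimethoxyphenoxy)acetic pivalic anhydride (not isolated) | CC(C)(C)C(=O)OC(=O)COc1c(OC)cc(Br)cc1OC | intermediate
5 | (S)-4-benzyl-3-[2-(4-bromo-2,6-dimethoxyphenoxy)acetyl]oxazolidin-2-one | O=C(COc1c(OC)cc(Br)cc1OC)N1C(=O)OC[C@@H]1Cc1ccccc1 | intermediate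
6 | 3,4-dimethoxybenzaldehyde | COc1ccc(C=O)cc1OC | starting material
7 | chloromagnesium (Z)-1-[(S)-4-benzyl-2-oxooxazolidin-3-yl]-2-(4-bromo-2,6-dimethoxyphenoxy)ethen-1-olate (not isolated) | Cl[Mg]O/C(=C\Oc1c(OC)cc(Br)cc1OC)N1C(=O)OC[C@@H]1Cc1ccccc1 | intermediate
8 | (S)-4-benzyl-3-[(2R,3R)-2-(4-bromo-2,6-dimethoxyphenoxy)-3-(3,4-dimethoxyphenyl)-3-(trimethylsilyloxy)propanoyl]oxazolidin-2-one (not isolated) | COc1ccc([C@@H](O[Si](C)(C)C)[C@H](C(=O)N3C(=O)OC[C@@H]3Cc4ccccc4)Oc2c(OC)cc(Br)cc2OC)cc1OC | intermediate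
9 | (S)-4-benzyl-3-[(2R,3R)-2-(4-bromo-2,6-dimethoxyphenoxy)-3-(3,4-dimethoxyphenyl)-3-hydroxypropanoyl]oxazolidin-2-one | COc1ccc([C@@H](O)[C@H](C(=O)N3C(=O)OC[C@@H]3Cc4ccccc4)Oc2c(OC)cc(Br)cc2OC)cc1OC | intermediate
10 | (1R,2S)-2-(4-bromo-2,6-dimethoxyphenoxy)-1-(3,4-dimethoxyphenyl)propane-1,3-diol | COc1ccc([C@@H](O)[C@H](CO)Oc2c(OC)cc(Br)cc2OC)cc1OC | intermediate
11 | (2S,3R)-2-(4-bromo-2,6-dimethoxyphenoxy)-3-(3,4-dimethoxyphenyl)-3-hydroxypropyl 4-methylbenzenesulfonate | COc1ccc([C@@H](O)[C@H](COS(=O)(=O)c3ccc(C)cc3)Oc2c(OC)cc(Br)cc2OC)cc1OC | intermediate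
12 | (1R,2S)-2-(4-bromo-2,6-dimethoxyphenoxy)-1-(3,4-dimethoxyphenyl)propan-1-ol | COc1ccc([C@@H](O)[C@H](C)Oc2c(OC)cc(Br)cc2OC)cc1OC | intermediate
13 | (E)-3-(4,4,5,5-tetramethyl-1,3,2-dioxaborolan-2-yl)prop-2-en-1-ol | CC1(C)OB(/C=C/CO)OC1(C)C | starting material
14 | (1R,2S)-1-(3,4-dimethoxyphenyl)-2-{4-[(E)-3-hydroxyprop-1-en-1-yl]-2,6-dimethoxyphenoxy}propan-1-ol | COc1ccc([C@@H](O)[C@H](C)Oc2c(OC)cc(/C=C/CO)cc2OC)cc1OC | target

Total step count: 7. Longest linear sequence: 7 steps (1 to 14; compounds 3, 6 and 13 enter as purchased materials).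

Steps most likely to fail:

1. Step 3, the anti-aldol addition. The aryloxy oxygen and its ortho-methoxy groups may compete with the oxazolidinone carbonyl group for magnesium, so that anti selectivity or the facial bias is lost, and addition to the electron-rich aldehyde may be slow. The fallback sets out from 2 and comes back at 10. Acid 2 would be coupled through anhydride 4 with (R)-4-benzyloxazolidin-2-one to give (R)-4-benzyl-3-[2-(4-bromo-2,6-dimethoxyphenoxy)acetyl]oxazolidin-2-one F1. Its dibutylboron enolate (Bu2BOTf, i-Pr2NEt, CH2Cl2, −78 °C) would add to 6 in an Evans syn-aldol reaction through a chair transition state to give the threo adduct (R)-4-benzyl-3-[(2R,3S)-2-(4-bromo-2,6-dimethoxyphenoxy)-3-(3,4-dimethoxyphenyl)-3-hydroxypropanoyl]oxazolidin-2-one F2, which already has the required C8 configuration. A Mitsunobu reaction with 4-nitrobenzoic acid (PPh3, diisopropyl azodicarboxylate, THF) would invert C7 to give (1R,2R)-3-[(R)-4-benzyl-2-oxooxazolidin-3-yl]-2-(4-bromo-2,6-dimethoxyphenoxy)-1-(3,4-dimethoxyphenyl)-3-oxopropyl 4-nitrobenzoate F3. LiBH4 would then cleave the ester and the auxiliary together to give diol 10.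

2. Step 6, the hydride displacement. The C7 alkoxide may close onto C9 to an oxetane or fragment the C7–C8 bond with loss of the tosylate, substitution beside the branched C8 may be slow, and the C–Br bond may be partly reduced. The fallback sets out from 10 and comes back at 12; it is a Mitsunobu-type reductive deoxygenation under non-basic conditions. Diol 10 would be treated with 2-nitrobenzenesulfonohydrazide, PPh3 and diethyl azodicarboxylate (THF, −30 °C), which should alkylate the sulfonamide nitrogen at the primary C9 only and give N-[(2S,3R)-2-(4-bromo-2,6-dimethoxyphenoxy)-3-(3,4-dimethoxyphenyl)-3-hydroxypropyl]-2-nitrobenzenesulfonohydrazide F4. On warming to 23 °C it would lose the sulfinic acid to give the monoalkyl diazene (1R,2S)-2-(4-bromo-2,6-dimethoxyphenoxy)-3-diazenyl-1-(3,4-dimethoxyphenyl)propan-1-ol F5, which would lose nitrogen to give 12 without passing through tosylate 11.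

3. Step 7, the Suzuki–Miyaura coupling. Oxidative addition into the electron-rich C–Br bond may be slow, so that protodeboronation or homocoupling of the alkenylboronate takes over. The fallback sets out from 12 and comes back at 14. A Heck reaction of 12 with methyl acrylate (Pd(OAc)2, P(o-tol)3, Et3N, DMF, 100 °C) would give methyl (E)-3-(4-{[(1R,2S)-1-(3,4-dimethoxyphenyl)-1-hydroxypropan-2-yl]oxy}-3,5-dimethoxyphenyl)prop-2-enoate F6, and i-Bu2AlH (CH2Cl2, −78 °C) would reduce the ester to the allylic alcohol 14.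

**Further compounds**
F1 | step 3 | (R)-4-benzyl-3-[2-(4-bromo-2,6-dimethoxyphenoxy)acetyl]oxazolidin-2-one | O=C(COc1c(OC)cc(Br)cc1OC)N1C(=O)OC[C@H]1Cc1ccccc1
F2 | step 3 | (R)-4-benzyl-3-[(2R,3S)-2-(4-bromo-2,6-dimethoxyphenoxy)-3-(3,4-dimethoxyphenyl)-3-hydroxypropanoyl]oxazolidin-2-one | COc1ccc([C@H](O)[C@H](C(=O)N3C(=O)OC[C@H]3Cc4ccccc4)Oc2c(OC)cc(Br)cc2OC)cc1OC
F3 | step 3 | (1R,2R)-3-[(R)-4-benzyl-2-oxooxazolidin-3-yl]-2-(4-bromo-2,6-dimethoxyphenoxy)-1-(3,4-dimethoxyphenyl)-3-oxopropyl 4-nitrobenzoate | COc1ccc([C@@H](OC(=O)c5ccc(cc5)[N+](=O)[O-])[C@H](C(=O)N3C(=O)OC[C@H]3Cc4ccccc4)Oc2c(OC)cc(Br)cc2OC)cc1OC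
F4 | step 6 | N-[(2S,3R)-2-(4-bromo-2,6-dimethoxyphenoxy)-3-(3,4-dimethoxyphenyl)-3-hydroxypropyl]-2-nitrobenzenesulfonohydrazide | COc1ccc([C@@H](O)[C@H](CN(N)S(=O)(=O)c3ccccc3[N+](=O)[O-])Oc2c(OC)cc(Br)cc2OC)cc1OC
F5 | step 6 | (1R,2S)-2-(4-bromo-2,6-dimethoxyphenoxy)-3-diazenyl-1-(3,4-dimethoxyphenyl)propan-1-ol | COc1ccc([C@@H](O)[C@H](CN=N)Oc2c(OC)cc(Br)cc2OC)cc1OC
F6 | step 7 | methyl (E)-3-(4-{[(1R,2S)-1-(3,4-dimethoxyphenyl)-1-hydroxypropan-2-yl]oxy}-3,5-dimethoxyphenyl)prop-2-enoate | COc1ccc([C@@H](O)[C@H](C)Oc2c(OC)cc(/C=C/C(=O)OC)cc2OC)cc1OC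
A1 | direct plan | (S)-2-hydroxy-N-methoxy-N-methylpropanamide | CON(C)C(=O)[C@H](C)O
A2 | direct plan | 2-iodo-1,3-dimethoxybenzene | COc1cccc(OC)c1I
A3 | direct plan | (S)-2-(2,6-dimethoxyphenoxy)-N-methoxy-N-methylpropanamide | CON(C)C(=O)[C@H](C)Oc1c(OC)cccc1OC
A4 | direct plan | (S)-1-(3,4-dimethoxyphenyl)-2-{4-[(E)-3-hydroxyprop-1-en-1-yl]-2,6-dimethoxyphenoxy}propan-1-one | COc1ccc(C(=O)[C@H](C)Oc2c(OC)cc(/C=C/CO)cc2OC)cc1OC
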